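Ring C is cut at O1–C8a and C4–C4a: ring A becomes an aryne, and the chain O1–C2–C3–C4 a β-oxy acyl unit whose two stereocentres are set beforehand by an anti aldol. In one operation the C2 alkoxide adds to 3,5-bis(benzyloxy)benzyne and the aryl anion formed acylates itself on a lactone carbonyl, closing the chromanone. The precursor is the aldol adduct of a butane-2,3-diacetal glycolate lactone, whose dioxanone ring activates C4, masks O3 and falls away in the same step. The step exploits the ortho placement of O1 and C4 on C8a/C4a and the C5 oxygen beside them, which polarises the aryne. Hydrogenolysis and selective 7-O-prenylation finish the route.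

Key step: step 4

Assumption: (5S,6S)-5,6-dimethoxy-5,6-dimethyl-1,4-dioxan-2-one (butane-2,3-diacetal-protected glycolic acid lactone) is treated as a purchasable enantiopure reagent; otherwise it is reachable in three steps from enantiopure 3-chloropropane-1,2-diol and butane-2,3-dione.

Step 1
Reactants: 1 3,5-bis(benzyloxy)phenol
Product: 2 3,5-bis(benzyloxy)-2-bromophenol
Conditions: NBS (1.0 equiv), i-Pr2NH (10 mol%), CH2Cl2, −78 °C to 0 °C
Reagents that add atoms: N-bromosuccinimide, O=C1CCC(=O)N1Br
Why: Amine-mediated, hydroxyl-directed electrophilic aromatic bromination should place bromine at C2, between OH and one benzyloxy group, in preference to the more hindered C4 between the two benzyloxy groups.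

Step 2
Reactants: 2 3,5-bis(benzyloxy)-2-bromophenol
Product: 5 3,5-bis(benzyloxy)-2-(trimethylsilyl)phenyl trifluoromethanesulfonate, via aryl trimethylsilyl ether 3 (not isolated), via lithium 2-silylphenoxide 4 (not isolated)
Conditions: HMDS, THF, 65 °C, then evaporation; n-BuLi, THF, −78 °C; Tf2O, −78 °C to rt
Reagents that add atoms: hexamethyldisilazane, C[Si](C)(C)N[Si](C)(C)C; trifluoromethanesulfonic anhydride, O=S(=O)(OS(=O)(=O)C(F)(F)F)C(F)(F)F
Why: O-silylation, bromine–lithium exchange and retro-Brook 1,3-migration of silicon from oxygen to C2 should give phenoxide 4 with silicon exactly where bromine stood, and triflic anhydride then traps the oxygen.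

Step 3
Reactants: 6 (5S,6S)-5,6-dimethoxy-5,6-dimethyl-1,4-dioxan-2-one; 7 4-(benzyloxy)benzaldehyde
Product: 9 (3R,5S,6S)-3-[(R)-[4-(benzyloxy)phenyl](hydroxy)methyl]-5,6-dimethoxy-5,6-dimethyl-1,4-dioxan-2-one, via lithium enolate 8 (not isolated)
Conditions: LiN(SiMe3)2, THF, −78 °C; then 7, −78 °C; AcOH quench at −78 °C
Reagents that add atoms: none
Why: In this lithium enolate aldol addition the aldehyde should attack the enolate face opposite the axial C5 methoxy group (sets C3 as R), and the ring-locked E(O)-enolate reacting through a closed chair six-membered transition state should give the anti carbinol (sets the benzylic centre as R).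

Step 4
Reactants: 5 3,5-bis(benzyloxy)-2-(trimethylsilyl)phenyl trifluoromethanesulfonate; 9 (3R,5S,6S)-3-[(R)-[4-(benzyloxy)phenyl](hydroxy)methyl]-5,6-dimethoxy-5,6-dimethyl-1,4-dioxan-2-one
Product: 13 (2R,3R)-5,7-bis(benzyloxy)-2-[4-(benzyloxy)phenyl]-3-hydroxychroman-4-one, via trimethylsilyl ether 10 (not isolated), via 3,5-bis(benzyloxy)benzyne 11 (not isolated), via ring-opened keto ketal 12 (not isolated)
Conditions: (a) 9, HMDS, TMSCl (cat.), THF, rt, then evaporation; (b) 5 (1.5 equiv), CsF, 18-crown-6, THF, 0 °C to rt; (c) 1 M HCl, THF, 40 °C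
Reagents that add atoms: none
Why: Proposed new method: fluoride unmasks both partners in a proton-free medium, the C2 alkoxide from silyl ether 10 and aryne 11 from 5; the alkoxide adds to the aryne carbon remote from the C5 benzyloxy group (forming O1–C8a), and the aryl anion left at C4a, flanked by two oxygens, attacks the dioxanone carbonyl (forming C4–C4a), after which the tetrahedral intermediate collapses, opens the dioxanone to keto ketal 12 with loss of methoxide, and aqueous acid frees the C3 hydroxyl. The closest known reaction type is the fluoride-triggered addition and acyl-transfer annulation of arynes with salicylate esters to xanthones, together with aryne insertion into the N–C(O) bond of β-lactams; it is extended here to a secondary aliphatic alkoxide and a lactone as acyl donor. Ring C closes by 6-exo-trig acyl substitution after an intermolecular O-arylation, a formal [4+2] annulation. No stereocentre is created: C2 and C3 come from 9 and no bond to either is broken, so the trans (2R,3R) array should be carried over unchanged. The step needs regioselectivity on the unsymmetrical aryne, which the inductively withdrawing C5–O bond beside the triple bond secures by sending the nucleophile to the distal carbon and placing the carbanion next to oxygen. It also needs acylation to outrun protonation and retro-aldol cleavage, which the absence of any O–H, the low standing concentration of alkoxide and the activated lactone carbonyl are chosen to secure.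

Step 5
Reactants: 13 (2R,3R)-5,7-bis(benzyloxy)-2-[4-(benzyloxy)phenyl]-3-hydroxychroman-4-one
Product: 14 (2R,3R)-3,5,7-trihydroxy-2-(4-hydroxyphenyl)chroman-4-one (aromadendrin)
Conditions: H2 (1 atm), 10% Pd/C, EtOAc/MeOH, rt
Reagents that add atoms: none
Why: Palladium-catalysed hydrogenolysis should cleave the three aryl benzyl ethers, while the ketone, the ring C ether and both stereocentres stay untouched under these neutral conditions.

Step 6
Reactants: 14 (2R,3R)-3,5,7-trihydroxy-2-(4-hydroxyphenyl)chroman-4-one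
Product: 15 7-prenyloxyaromadendrin, (2R,3R)-3,5-dihydroxy-2-(4-hydroxyphenyl)-7-[(3-methylbut-2-en-1-yl)oxy]chroman-4-one
Conditions: prenyl bromide (1.05 equiv), K2CO3 (1.0 equiv), acetone, rt, argon
Reagents that add atoms: 1-bromo-3-methylbut-2-ene, CC(C)=CCBr
Why: In this Williamson etherification one equivalent of mild base should ionise only the 7-OH (para to the C4 carbonyl and the most acidic phenol), since 5-OH is held in a hydrogen bond to C4=O, 4'-OH is less acidic and 3-OH is an alcohol, so the prenyl group should enter at O7 without touching the stereocentres.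

Compound list
1 | 3,5-bis(benzyloxy)phenol | Oc1cc(OCc2ccccc2)cc(OCc2ccccc2)c1 | starting material
2 | 3,5-bis(benzyloxy)-2-bromophenol | Oc1cc(OCc2ccccc2)cc(OCc2ccccc2)c1Br | intermediate
3 | [3,5-bis(benzyloxy)-2-bromophenoxy]trimethylsilane | C[Si](C)(C)Oc1cc(OCc2ccccc2)cc(OCc2ccccc2)c1Br | intermediate (not isolated)
4 | lithium 3,5-bis(benzyloxy)-2-(trimethylsilyl)phenoxide | [Li+].[O-]c1cc(OCc2ccccc2)cc(OCc2ccccc2)c1[Si](C)(C)C | intermediate (not isolated)
5 | 3,5-bis(benzyloxy)-2-(trimethylsilyl)phenyl trifluoromethanesulfonate | C[Si](C)(C)c1c(OS(=O)(=O)C(F)(F)F)cc(OCc2ccccc2)cc1OCc1ccccc1 | intermediate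
6 | (5S,6S)-5,6-dimethoxy-5,6-dimethyl-1,4-dioxan-2-one | O=C1CO[C@](C)(OC)[C@@](C)(OC)O1 | starting material
7 | 4-(benzyloxy)benzaldehyde | O=Cc1ccc(OCc2ccccc2)cc1 | starting material
8 | lithium (5S,6S)-5,6-dimethoxy-5,6-dimethyl-5,6-dihydro-1,4-dioxin-2-olate (enolate of 6) | [Li+].[O-]C1=CO[C@](C)(OC)[C@@](C)(OC)O1 | intermediate (not isolated)
9 | (3R,5S,6S)-3-[(R)-[4-(benzyloxy)phenyl](hydroxy)methyl]-5,6-dimethoxy-5,6-dimethyl-1,4-dioxan-2-one | O=C1[C@@H]([C@H](O)c2ccc(OCc3ccccc3)cc2)O[C@](C)(OC)[C@@](C)(OC)O1 | intermediate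
10 | (3R,5S,6S)-3-[(R)-[4-(benzyloxy)phenyl](trimethylsilyloxy)methyl]-5,6-dimethoxy-5,6-dimethyl-1,4-dioxan-2-one | O=C1[C@@H]([C@H](O[Si](C)(C)C)c2ccc(OCc3ccccc3)cc2)O[C@](C)(OC)[C@@](C)(OC)O1 | intermediate (not isolated)
11 | 3,5-bis(benzyloxy)benzyne (1,2-didehydro-3,5-bis(benzyloxy)benzene) | C1#CC(OCc2ccccc2)=CC(OCc2ccccc2)=C1 | intermediate (not isolated)
12 | (2R,3R)-5,7-bis(benzyloxy)-2-[4-(benzyloxy)phenyl]-3-{[(2S)-2-methoxy-3-oxobutan-2-yl]oxy}chroman-4-one | C(c1ccccc1)Oc1cc(OCc3ccccc3)c2c(c1)O[C@H](c1ccc(OCc3ccccc3)cc1)[C@@H](O[C@](C)(OC)C(C)=O)C2=O | intermediate (not isolated)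
13 | (2R,3R)-5,7-bis(benzyloxy)-2-[4-(benzyloxy)phenyl]-3-hydroxychroman-4-one | O(Cc1ccccc1)c1cc(OCc3ccccc3)c2c(c1)O[C@H](c1ccc(OCc3ccccc3)cc1)[C@@H](O)C2=O | intermediate
14 | (2R,3R)-3,5,7-trihydroxy-2-(4-hydroxyphenyl)chroman-4-one (aromadendrin) | Oc1cc(O)c2c(c1)O[C@H](c1ccc(O)cc1)[C@@H](O)C2=O | intermediate
15 | 7-prenyloxyaromadendrin | CC(C)=CCOc1cc(O)c2c(c1)O[C@H](c1ccc(O)cc1)[C@@H](O)C2=O | target

Total step count: 6. Longest linear sequence: 5 steps (1 → 2 → 5 → 13 → 14 → 15).

Steps most likely to fail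

Step 4 (proposed new method). The aryl anion may be protonated before it reaches the lactone carbonyl, the transient alkoxide may undergo retro-aldol cleavage, or the liberated methoxide may open ring C by β-elimination and erode the stereocentres. Fallback with known chemistry, setting out from 1 and 7 and returning at 13: Friedel–Crafts acetylation of 1 (Ac2O, BF3·OEt2) ortho to the hydroxyl should give 1-[2,4-bis(benzyloxy)-6-hydroxyphenyl]ethan-1-one F1; Claisen–Schmidt condensation with 7 (KOH, EtOH) should give (E)-1-[2,4-bis(benzyloxy)-6-hydroxyphenyl]-3-[4-(benzyloxy)phenyl]prop-2-en-1-one F2; MOMCl/i-Pr2NEt should give (E)-1-[2,4-bis(benzyloxy)-6-(methoxymethoxy)phenyl]-3-[4-(benzyloxy)phenyl]prop-2-en-1-one F3; Julia–Colonna epoxidation (poly-L-leucine, urea–H2O2, DBU, THF) should give [2,4-bis(benzyloxy)-6-(methoxymethoxy)phenyl]{(2R,3S)-3-[4-(benzyloxy)phenyl]oxiran-2-yl}methanone F4; HCl in MeOH/THF then removes the acetal, and the freed phenol opens the epoxide at the benzylic carbon with inversion (6-endo) to give 13.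

Step 6. Site selectivity may be lost through alkylation at O4' or at ring A carbon, and the base may epimerise or air-oxidise the dihydroflavonol. Fallback, setting out from 14 and returning at 15: peracetylation (Ac2O, pyridine, DMAP) should give (2R,3R)-3,5,7-triacetoxy-2-(4-acetoxyphenyl)chroman-4-one F5; PhSH/imidazole in NMP at 0 °C should cleave only the 7-O-acetyl group, the aryl ester para to the C4 carbonyl, to give the 7-hydroxy triacetate F6; Mitsunobu etherification with 3-methylbut-2-en-1-ol (PPh3, DIAD, THF) under neutral conditions should give the 7-O-prenyl triacetate F7; catalytic K2CO3 in MeOH at 0 °C under argon removes the three acetates to give 15.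

Step 1. Bromination may occur para to the hydroxyl (between the two benzyloxy groups) or twice. Fallback, setting out from 1 and returning at 5: i-PrNCO/Et3N should give 3,5-bis(benzyloxy)phenyl N-isopropylcarbamate F8; in situ N-silylation (TBSOTf, TMEDA), carbamate-directed ortho-lithiation (n-BuLi, TMEDA, −78 °C) and TMSCl should give 3,5-bis(benzyloxy)-2-(trimethylsilyl)phenyl N-isopropylcarbamate F9, the position being fixed by the carbamate as the strongest directing group; Et2NH/DBU frees 3,5-bis(benzyloxy)-2-(trimethylsilyl)phenol F10; Tf2O/pyridine gives 5.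

Further compounds
F1 | step 4 | 1-[2,4-bis(benzyloxy)-6-hydroxyphenyl]ethan-1-one | CC(=O)c1c(O)cc(OCc2ccccc2)cc1OCc1ccccc1
F2 | step 4 | (E)-1-[2,4-bis(benzyloxy)-6-hydroxyphenyl]-3-[4-(benzyloxy)phenyl]prop-2-en-1-one | O=C(/C=C/c1ccc(OCc2ccccc2)cc1)c1c(O)cc(OCc2ccccc2)cc1OCc1ccccc1
F3 | step 4 | (E)-1-[2,4-bis(benzyloxy)-6-(methoxymethoxy)phenyl]-3-[4-(benzyloxy)phenyl]prop-2-en-1-one | O=C(/C=C/c1ccc(OCc2ccccc2)cc1)c1c(OCOC)cc(OCc2ccccc2)cc1OCc1ccccc1
F4 | step 4 | [2,4-bis(benzyloxy)-6-(methoxymethoxy)phenyl]{(2R,3S)-3-[4-(benzyloxy)phenyl]oxiran-2-yl}methanone | O=C([C@@H]1O[C@H]1c1ccc(OCc2ccccc2)cc1)c1c(OCOC)cc(OCc2ccccc2)cc1OCc1ccccc1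
F5 | step 6 | (2R,3R)-3,5,7-triacetoxy-2-(4-acetoxyphenyl)chroman-4-one | CC(=O)Oc1cc(OC(C)=O)c2c(c1)O[C@H](c1ccc(OC(C)=O)cc1)[C@@H](OC(C)=O)C2=O
F6 | step 6 | (2R,3R)-3,5-diacetoxy-2-(4-acetoxyphenyl)-7-hydroxychroman-4-one | Oc1cc(OC(C)=O)c2c(c1)O[C@H](c1ccc(OC(C)=O)cc1)[C@@H](OC(C)=O)C2=O
F7 | step 6 | (2R,3R)-3,5-diacetoxy-2-(4-acetoxyphenyl)-7-[(3-methylbut-2-en-1-yl)oxy]chroman-4-one | CC(C)=CCOc1cc(OC(C)=O)c2c(c1)O[C@H](c1ccc(OC(C)=O)cc1)[C@@H](OC(C)=O)C2=O
F8 | step 1 | 3,5-bis(benzyloxy)phenyl N-isopropylcarbamate | CC(C)NC(=O)Oc1cc(OCc2ccccc2)cc(OCc2ccccc2)c1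
F9 | step 1 | 3,5-bis(benzyloxy)-2-(trimethylsilyl)phenyl N-isopropylcarbamate | CC(C)NC(=O)Oc1cc(OCc2ccccc2)cc(OCc2ccccc2)c1[Si](C)(C)C
F10 | step 1 | 3,5-bis(benzyloxy)-2-(trimethylsilyl)phenol | Oc1cc(OCc2ccccc2)cc(OCc2ccccc2)c1[Si](C)(C)C
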